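**Retrosynthetic overview**

- Ring numbering used throughout: C1 carbinol carbon (OH and one prenyl), C2 enol carbon, C3 isobutyryl-bearing carbon, C4 ketone, C5 gem-diprenyl carbon, C6 ketone. The route rests on quaternary C5: it keeps the six-membered ring dearomatised, so that without its C1 prenyl group the molecule is an achiral C1/C6 enediol with a prochiral, nucleophilic C1.
- Key disconnection: the C1–CH2 bond, by palladium-catalysed asymmetric prenylation of that enediol with tert-butyl prenyl carbonate. This sets the only stereocentre and closes no ring.
- Second disconnection: the two C5–CH2 bonds, by dearomative twofold C-prenylation of the aromatic 2,3,4,6-tetrahydroxy ketone. A free C1 hydroxyl would draw the second prenyl group to C1 (the reactivity the key step itself uses), so the C1 and C6 oxygens are held in a diphenylmethylene ketal for this step and freed afterwards by dilute acid.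
- Third disconnection: the aryl–acyl bond and three O–CH3 bonds, by Friedel-Crafts isobutyrylation of 3,4,5-trimethoxyphenol and BBr3 demethylation. The carbocycle is the arene of the starting phenol; the only ring closed is the temporary dioxole (step 3), opened again in step 5.

Key step: step 7

Assumption: the (R,R)-ligand is taken to give the (R)-configured product; the sense of induction cannot be derived with certainty for this nucleophile class, and the (S,S)-ligand is used instead if the first run shows the opposite sense.

**Route**

Step 1
Reactants: 1 3,4,5-trimethoxyphenol; 2 isobutyryl chloride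
Product: 3 1-(6-hydroxy-2,3,4-trimethoxyphenyl)-2-methylpropan-1-one
Conditions: AlCl3 (2.2 equiv), CH2Cl2, 0 °C to rt; dilute aq. HCl work-up
Reagents that add atoms: none
Why: Friedel-Crafts acylation in which the phenol directs the acylium ion to its ortho carbon (the two open ring positions are equivalent) and the aluminium chelate of the ortho-hydroxy ketone prevents a second acylation; any loss of the methyl group ortho to the ketone is harmless because step 2 removes all three.

Step 2
Reactants: 3 1-(6-hydroxy-2,3,4-trimethoxyphenyl)-2-methylpropan-1-one
Product: 4 2-methyl-1-(2,3,4,6-tetrahydroxyphenyl)propan-1-one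
Conditions: BBr3 (5 equiv), CH2Cl2, −78 °C to rt; MeOH then H2O quench; handled under Ar
Reagents that add atoms: none
Why: Lewis-acid aryl methyl ether cleavage, in which BBr3 complexes each ether oxygen and bromide removes the methyl group as bromomethane while the aryl ketone is untouched.

Step 3
Reactants: 4 2-methyl-1-(2,3,4,6-tetrahydroxyphenyl)propan-1-one
Product: 5 1-(4,6-dihydroxy-2,2-diphenyl-1,3-benzodioxol-5-yl)-2-methylpropan-1-one
Conditions: Ph2CCl2 (1.1 equiv), K2CO3 (2.5 equiv), degassed MeCN, rt to 50 °C, Ar
Reagents that add atoms: dichlorodiphenylmethane, ClC(Cl)(c1ccccc1)c1ccccc1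
Why: Base-mediated ketalisation of a catechol pair with a gem-dichloride, in which the most acidic hydroxyl (C6–OH, para to the ketone) is alkylated first and its only neighbour (C1–OH) closes the dioxole while the two ketone-chelated hydroxyls stay free; with the C1 oxygen tied up, C1 should no longer compete with C5 for a prenyl group as it would in the free tetraol.

Step 4
Reactants: 5 1-(4,6-dihydroxy-2,2-diphenyl-1,3-benzodioxol-5-yl)-2-methylpropan-1-one; 6 prenyl bromide (2.3 equiv)
Product: 8 4-hydroxy-5-(2-methylpropanoyl)-7,7-bis(3-methylbut-2-en-1-yl)-2,2-diphenyl-1,3-benzodioxol-6(7H)-one, via C5-monoprenyl ketal 7 (not isolated)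
Conditions: NaOMe (2.5 equiv), degassed MeOH, 0 °C to rt, Ar; dilute aq. HCl work-up
Reagents that add atoms: none
Why: Dearomative C-alkylation of an acylphloroglucinol-type phenoxide, as used for lupulone-type hop acids: C5 is ortho and para to the two phenoxide oxygens and is the only ring carbon bearing hydrogen, so the first prenyl group enters there with rearomatisation to 7 and the second at the same carbon gives the gem-diprenyl dienone, held as its stabilised β-triketone enolate, while C1 carries a dioxole oxygen and C3 the acyl group.

Step 5
Reactants: 8 4-hydroxy-5-(2-methylpropanoyl)-7,7-bis(3-methylbut-2-en-1-yl)-2,2-diphenyl-1,3-benzodioxol-6(7H)-one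
Product: 9 3,4,5-trihydroxy-2-(2-methylpropanoyl)-6,6-bis(3-methylbut-2-en-1-yl)cyclohexa-2,4-dien-1-one (the achiral C1/C6 enediol)
Conditions: 1 M aq. HCl, degassed THF, 40 °C, Ar; extraction into aq. NaHCO3, re-acidification; used at once
Reagents that add atoms: none
Why: Acid hydrolysis of the ketal, which after dearomatisation is an enol ether of a vinylogous acid and should therefore release benzophenone and the enediol in dilute acid that leaves the prenyl double bonds alone; 9 is a reductone and is kept free of air.

Step 6
Reactants: 10 prenol
Product: 11 tert-butyl prenyl carbonate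
Conditions: Boc2O, n-Bu4NHSO4 (cat.), 30% aq. NaOH, CH2Cl2, 0 °C to rt
Reagents that add atoms: di-tert-butyl dicarbonate, CC(C)(C)OC(=O)OC(=O)OC(C)(C)C
Why: Phase-transfer acylation of the primary allylic alkoxide with Boc2O gives the mixed carbonate, the standard ionisable partner for palladium-catalysed allylic alkylation.

Step 7
Reactants: 9 the C1/C6 enediol; 11 tert-butyl prenyl carbonate (1.2 equiv)
Product: 12 (4R)-3,4-dihydroxy-2-(2-methylpropanoyl)-4,6,6-tris(3-methylbut-2-en-1-yl)cyclohex-2-ene-1,5-dione (target)
Conditions: Pd2(dba)3·CHCl3 (2.5 mol %), (R,R)-DACH-phenyl Trost ligand [(1R,2R)-N,N'-bis(2-diphenylphosphinobenzoyl)cyclohexane-1,2-diamine, 7.5 mol %], 1,1,3,3-tetramethylguanidine (1.0 equiv), degassed CH2Cl2, 0 °C, Ar; cold 1 M HCl work-up, chromatography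
Reagents that add atoms: none
Why: Proposed new method: zerovalent palladium ionises 11 to a cationic π-(1,1-dimethylallyl) complex of divalent palladium, CO2 and tert-butoxide; tetramethylguanidine removes the β-triketone proton of 9 and tert-butoxide the C6–OH proton, so the dianion carries carbanion character at C1 (between the C6 and C2 carbonyl-type carbons) and attacks the CH2 terminus of the allyl ligand on the face away from the metal, forming the C1–CH2 bond, turning C6 into a ketone and returning zerovalent palladium. The closest known reactions are the palladium-catalysed asymmetric allylic alkylation (Tsuji-Trost reaction) of β-keto ester and cyclic 1,3-diketone enolates to fully substituted carbons and the palladium-catalysed C-allylation of reductones at their hydroxyl-bearing carbon; an asymmetric prenylation of a hydroxy-diketonate of this kind is the extension. No ring is closed. The C1 stereocentre is set by the chiral pocket of the ligand, which must distinguish the enantiotopic faces of the planar dianion through the difference between its C2 enol/C3 acyl flank and its C6 ketone/C5 gem-diprenyl flank. The step needs C- over O-alkylation, linear over branched attack and C1 over other carbons: O-prenyl enol ethers re-ionise on the catalyst while the C–C bond does not, outer-sphere attack of a stabilised anion goes to the unsubstituted allyl terminus, and the only other carbanionic carbon, C3, is acylated while C5 is quaternary. Work-up is cold and acidic because the new tertiary α-ketol could otherwise undergo base-induced acyloin ring contraction.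

**Compound list**

1 | 3,4,5-trimethoxyphenol | COc1cc(O)cc(OC)c1OC | starting material
2 | isobutyryl chloride | CC(C)C(Cl)=O | starting material
3 | 1-(6-hydroxy-2,3,4-trimethoxyphenyl)-2-methylpropan-1-one | COc1cc(O)c(C(=O)C(C)C)c(OC)c1OC | intermediate
4 | 2-methyl-1-(2,3,4,6-tetrahydroxyphenyl)propan-1-one | CC(C)C(=O)c1c(O)cc(O)c(O)c1O | intermediate
5 | 1-(4,6-dihydroxy-2,2-diphenyl-1,3-benzodioxol-5-yl)-2-methylpropan-1-one (ketal across the C1 and C6 oxygens) | CC(C)C(=O)c1c(O)cc2OC(c3ccccc3)(c3ccccc3)Oc2c1O | intermediate
6 | prenyl bromide (1-bromo-3-methylbut-2-ene) | CC(C)=CCBr | starting material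
7 | 1-[4,6-dihydroxy-7-(3-methylbut-2-en-1-yl)-2,2-diphenyl-1,3-benzodioxol-5-yl]-2-methylpropan-1-one (C5-monoprenyl ketal, not isolated) | CC(C)C(=O)c1c(O)c(CC=C(C)C)c2OC(c3ccccc3)(c3ccccc3)Oc2c1O | intermediate
8 | 4-hydroxy-5-(2-methylpropanoyl)-7,7-bis(3-methylbut-2-en-1-yl)-2,2-diphenyl-1,3-benzodioxol-6(7H)-one | CC(C)C(=O)C1=C(O)C2=C(OC(c3ccccc3)(c3ccccc3)O2)C(CC=C(C)C)(CC=C(C)C)C1=O | intermediate
9 | 3,4,5-trihydroxy-2-(2-methylpropanoyl)-6,6-bis(3-methylbut-2-en-1-yl)cyclohexa-2,4-dien-1-one (achiral C1/C6 enediol, key-step precursor) | CC(C)=CCC1(CC=C(C)C)C(=O)C(C(=O)C(C)C)=C(O)C(O)=C1O | intermediate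
10 | prenol (3-methylbut-2-en-1-ol) | CC(C)=CCO | starting material
11 | tert-butyl prenyl carbonate | CC(C)=CCOC(=O)OC(C)(C)C | intermediate
12 | (4R)-3,4-dihydroxy-2-(2-methylpropanoyl)-4,6,6-tris(3-methylbut-2-en-1-yl)cyclohex-2-ene-1,5-dione | CC(C)=CCC1(CC=C(C)C)C(=O)C(C(=O)C(C)C)=C(O)[C@](O)(CC=C(C)C)C1=O | target

**Step count**

Total steps: 7. Longest linear sequence: 6 (steps 1, 2, 3, 4, 5, 7); step 6 is a one-step side branch.

**Steps most likely to fail**

Step 7. The risk is poor enantioface discrimination, because the two flanks of the planar dianion differ only at some distance from C1. Branched attack on the allyl ligand and oxidation of the electron-rich dianion are further risks. The fallback uses known chemistry and sets out from 9. The enediol is C-prenylated without chiral control using prenyl bromide 6 and NaOMe in degassed MeOH at 0 °C, the alkylation of a cyclic 2-hydroxy-1,3-diketonate at its hydroxyl-bearing carbon by which hop α-acid skeletons are assembled. This should give racemic 3,4-dihydroxy-2-(2-methylpropanoyl)-4,6,6-tris(3-methylbut-2-en-1-yl)cyclohex-2-ene-1,5-dione F1. The enantiomers are then separated by preparative HPLC on a polysaccharide chiral stationary phase, and the (R)-enantiomer is 12, where the fallback rejoins the route.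

Step 4. The risk is O-prenylation outrunning C-prenylation, and the sequence stalling after the first prenyl group at 7. The fallback sets out from 5 and replaces the SN2 alkylation by allylic substitution under Pd(PPh3)4 (zerovalent palladium) with carbonate 11 (2.2 equiv) in THF at rt. O-Prenyl ethers re-ionise on the metal, so material should collect in the twofold C5-alkylated product. The fallback passes through 7, returns at 8 and makes no compound outside the list (F0).

Step 5. The risk is acid-induced cyclisation of a prenyl group onto a neighbouring enol oxygen before the ketal is gone, and air oxidation of the enediol during isolation. The fallback sets out from 4 and changes the mask to a cyclic orthoformate, which opens in far weaker acid. HC(OEt)3 with Amberlyst 15 in toluene at reflux should give 1-(2-ethoxy-4,6-dihydroxy-1,3-benzodioxol-5-yl)-2-methylpropan-1-one F2; the regioisomer across the C1 and C2 oxygens would converge on the same enediol. Prenylation as in step 4 passes through 1-[2-ethoxy-4,6-dihydroxy-7-(3-methylbut-2-en-1-yl)-1,3-benzodioxol-5-yl]-2-methylpropan-1-one F3 (not isolated) to 2-ethoxy-4-hydroxy-5-(2-methylpropanoyl)-7,7-bis(3-methylbut-2-en-1-yl)-1,3-benzodioxol-6(7H)-one F4. Treatment with 0.1 M HCl in degassed THF/H2O at 0 °C to rt, followed by NaHCO3 extraction, should hydrolyse the orthoester through to 9, where the fallback rejoins the route.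

**Further compounds**

F1 | step 7 | racemic 3,4-dihydroxy-2-(2-methylpropanoyl)-4,6,6-tris(3-methylbut-2-en-1-yl)cyclohex-2-ene-1,5-dione | CC(C)=CCC1(CC=C(C)C)C(=O)C(C(=O)C(C)C)=C(O)C(O)(CC=C(C)C)C1=O
F0 | step 4 | none | none
F2 | step 5 | 1-(2-ethoxy-4,6-dihydroxy-1,3-benzodioxol-5-yl)-2-methylpropan-1-one | CCOC1Oc2cc(O)c(C(=O)C(C)C)c(O)c2O1
F3 | step 5 | 1-[2-ethoxy-4,6-dihydroxy-7-(3-methylbut-2-en-1-yl)-1,3-benzodioxol-5-yl]-2-methylpropan-1-one | CCOC1Oc2c(CC=C(C)C)c(O)c(C(=O)C(C)C)c(O)c2O1
F4 | step 5 | 2-ethoxy-4-hydroxy-5-(2-methylpropanoyl)-7,7-bis(3-methylbut-2-en-1-yl)-1,3-benzodioxol-6(7H)-one | CCOC1OC2=C(O1)C(O)=C(C(=O)C(C)C)C(=O)C2(CC=C(C)C)CC=C(C)C
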